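The runs were computed for substances that don't exist; the scatter is artificial.

A closed flask at constant volume gets its charges once, so we ask how much monomer the initiator charge can put into chains before growth in that flask stalls.

| flask | free monomer | protic impurity | initiator | temperature | remark | time |
|---|---|---|---|---|---|---|
| amber | 0.84 M | 0.024 M | 84 mM | 72 °C | run made earlier |  |
| blue | 0.84 M | 0.037 M | 84 mM | 122 °C | run made earlier |  |
| west | 0.84 M | 0.0168 M | 84 mM | 140 °C |  | 2.0 h |
| north-west | 0.84 M | 0.0168 M | 84 mM | 50 °C |  | 2.0 h |
| south | 0.84 M | 0.0168 M | 84 mM | 80 °C |  | 2.0 h |
| north-east | 0.84 M | 0.0168 M | 84 mM | 110 °C |  | 2.0 h |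

- amber (time / h: monomer in chains / %): 12.0: 21.4; 25.0: 38.3; 40.0: 52.0; 60.0: 63.9
- blue (time / h: monomer in chains / %): 1.00: 60.7; 2.00: 76.6; 3.00: 79.5; 4.00: 81.1; 5.00: 83.0

(standard deviation of a reading: 1 percentage point)

- the flask that comes out highest in amount of monomer in chains, in percent of the free monomer charged, or "all alike" when all lie within 1.5 percentage points (west / north-west / south / north-east / all alike)
- monomer in chains at the end, in percent of the free monomer charged, west
- monomer in chains at the end, in percent of the free monomer charged, north-west
- monomer in chains at the end, in percent of the free monomer charged, south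
- monomer in chains at the end, in percent of the free monomer charged, north-east

- what was read earlier has a scatter of 1 percentage point, one standard deviation
- a reading or a percentage of monomer in chains counts all its forms, free or not

We begin by comparing rates at two moments of the blue run. The log of what is not yet in chains falls at 0.934 h⁻¹ up to 1.00 h, but at 0.0936 h⁻¹ from 3.00 h to 5.00 h, so the later rate is far lower. We suppose that the centres carrying growth die (dead-end polymerisation), so that the total fall goes with the initiator charged. The last blue reading gives 21.1 M⁻¹ for the stall number, the natural log of the fall in what is not in chains, per mole per litre of initiator charged, once growth has stalled.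

West has the same initiator charge, so this number unchanged would give 83.0 %. The weak link is temperature, for west stands at 140 °C and the blue run at 122 °C, and we let it carry the change although the protic impurity differs too, 0.0168 M in west against 0.037 M in the blue run. To reforge it we turn to the amber run, whose rate slips from 0.0201 h⁻¹ in its first interval to 0.0142 h⁻¹ in its last. That is a slowing of 0.007787 h⁻¹. Rate over slowing, per initiator, gives a rough reading of 30.7 M⁻¹, higher than the blue value. Carrying that drift on to west, with the protic impurity charges of 0.024 M in the amber run and 0.037 M in the blue run set aside, gives 18.4 M⁻¹, and we commit to 78.7 % for west, taking it as stalled by 2.0 h.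

The forecast, made separately, sets west lower than we do, at 76 %, with north-west at 0.5 %, south at 9.5 % and north-east at 69 %. Its choice is west: “West probably wins, narrowly.”

The flasks give 74.6 % for west, 0.647 % for north-west, 6.88 % for south and 57.9 % for north-east, so the highest is west.

    protic impurity + free monomer → quenched substrate (k = 0.0240 M⁻¹ s⁻¹, Ea = 92.0 kJ mol⁻¹)
    living end → dead end (k = 6.90 × 10⁻⁵ s⁻¹, Ea = 129 kJ mol⁻¹)
    crystals ⇌ monomer in chains, rate k3*(cs3 - [monomer in chains]) while solid is left; crystals form when [monomer in chains] > cs3 (solubility = 0.710 M, k = 0.0450 s⁻¹)
    free monomer + initiator → living end + monomer in chains (k = 7.70 × 10⁻⁴ M⁻¹ s⁻¹, Ea = 73.0 kJ mol⁻¹)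
    free monomer + living end → monomer in chains + living end, rate k5*[living end]*[free monomer] (k = 0.00210 M⁻¹ s⁻¹, Ea = 99.0 kJ mol⁻¹)
    (constants at 110 °C)

West has come to rest: it holds 6.34 × 10⁻⁵ M of living end at 2.00 h and stands at 74.7 % at 20.0 h. North-east, which the flask sets lower than the forecast does, has not: it holds 0.0546 M of living end at 2.00 h and reaches 91.2 % at 20.0 h, crystals counted. Read at rest, west has a stall number of 16.3 M⁻¹, below our 18.4 M⁻¹.

For the neighbour of west charged with 0.034 M of initiator, that stall number gives 42.5 %. The computed flask gives 42.5 %.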